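(The readings are calculated on assumed constants.)

At the late end of Wednesday's run the solid substrate still read 70.3 %, so I took the flask as a slurry feeding a small dissolved pool, reckoned Sunday's flask from that late side and joined it to the early readings.

| flask | solid substrate | reagent | remark | time |
|---|---|---|---|---|
| Sunday's | 24 mM | 36 mM | the very flask that is asked about, followed so far |  |
| Wednesday's | 24 mM | 72 mM | run made earlier |  |
| flask | 24 mM | 36.0 mM |  | 2.5 h |

| run | time / min | solid substrate / % | first product / % | other mono adduct / % |
|---|---|---|---|---|
| Sunday's | 15.0 | 94.6 | 0.3 | 0.1 |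
| Sunday's | 30.0 | 90.5 | 1.0 | 0 |
| Sunday's | 50.0 | 85.8 | 3.0 | 0.7 |
| Sunday's | 60.0 | 84.4 | 3.5 | 1.2 |
| Wednesday's | 25.0 | 92.4 | 2.0 | 1.2 |
| Wednesday's | 50.0 | 85.0 | 3.7 | 0.4 |
| Wednesday's | 80.0 | 78.6 | 7.4 | 2.7 |
| Wednesday's | 120 | 70.3 | 12.9 | 3.5 |

(readings scatter by 0.5 percentage points)

* how much solid substrate there is at 2.5 h, in percent of the solid substrate charged (only what is still solid)
* how much first product there is at 2.5 h, in percent of the solid substrate charged
* how much other mono adduct there is at 2.5 h, in percent of the solid substrate charged
* how much double product there is at 2.5 h, in percent of the solid substrate charged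

- solid substrate is a solid; its amount is given per volume of the solution
- at the start none of the solid substrate is in solution

1. Reagent. By hand, doubling [reagent] should leave dissolving untouched and double the reaction. At 50.0 min the solid substrate read 85.8 % on Sunday and 85.0 % on Wednesday, a gap of 0.8 percentage points at a scatter of 0.5 points, so I took the early loss as dissolving. Late on Wednesday, first product and other mono adduct together gained 6.3 points in 40.0 min. I treated that gain as pseudo-first-order in the dissolved pool and proportional to [reagent], and scaled it to Sunday's flask, which gave 11.8 % of those two products at 2.5 h.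

2. Solid substrate. By hand, a pool that levels off stands at a fixed concentration, so a larger charge should shrink the percentages of the dissolved substrate and the products and raise that of the solid substrate. I named the hold-up, the dissolved substrate in mM, read as the charge minus solid, first product and other mono adduct. It read 2.62 mM at Sunday's last reading and 3.19 mM at Wednesday's.

3. Time. Joining the two ends, I expected 74.9 % solid substrate.

The forecast gave 73.5 % (69 % to 77 %) solid substrate, 10.5 % (7.5 % to 14 %) first product, 2.5 % (1.3 % to 4.2 %) other mono adduct and 1 % (0.2 % to 3 %) double product, holding that “Dissolved substrate therefore levels off near saturation”. Its solid substrate stood lower than mine.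

The flask gave 69.9 %, 9.99 %, 2.86 % and 1.31 %, in that order.

    starting material + reagent → first product (k = 0.00360 M⁻¹ s⁻¹)
    reagent + first product → double product (k = 1.40 × 10⁻⁴ M⁻¹ s⁻¹)
    reagent + other mono adduct → double product (k = 0.00280 M⁻¹ s⁻¹)
    first product ⇌ isomer of the product (K = 0.500, k = 6.00 × 10⁻⁵ s⁻¹)
    starting material + reagent → other mono adduct (k = 0.00120 M⁻¹ s⁻¹)
    solid substrate ⇌ starting material, rate k6*(cs6 - [starting material]) while solid is left; crystals form when [starting material] > cs6 (solubility = 5.20 mM, k = 3.10 × 10⁻⁴ s⁻¹)

Starting material stood at 3.39 mM in Sunday's flask at 2.50 h, beside my hold-up of 3.19 mM. The neighbour charged with 96 mM of solid substrate tests that figure: the same hold-up over its charge gave me 3.32 %, and it held 3.54 % starting material. Its charge being four times as large, I scaled first product to a quarter of Sunday's, 2.50 %, and the neighbour's first product stood at 2.50 %.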